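Seconds are the unit for this flask: starting material goes in evenly over 150 s, and the question is how that dosing time, T, compares with the mean life τ of starting material in the flask, the reciprocal of its apparent first-order constant.

| setting | Tuesday's | Sunday's | flask |
|---|---|---|---|
| starting material | 0.10 M (fed, over 2.5 min) | 0.10 M (fed, over 2.5 min) | 0.10 M (fed, over 2.5 min) |
| reagent | 0.11 M | 0.074 M | 0.110 M |
| free catalyst | 0.23 mM | 0.23 mM | 0.23 mM |
| remark | the very flask that is asked about, followed so far | run made earlier |  |
| time |  |  | 2.5 min |

Tuesday's run (percent of the starting material charged): time / s: product / % = 10.0: 0.5; 15.0: 1.0; 25.0: 3.6; 30.0: 4.0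

Sunday's run (percent of the starting material charged): time / min: product / % = 0.333: 1.8; 0.833: 10.2; 1.50: 24.5; 2.50: 49.2

(scatter of a reading: 0.3 percentage points)

- percentages count the whole charge, also what has not yet gone in

1. amount of product in percent of the starting material charged, at 15 s, 50 s, 1.5 min and 2.5 min

Two extreme versions can be done in the head. As long as consumption is small beside the feed, the product fraction at time t is about t squared over 2τT. Tuesday's reading of 4.0 % at 30.0 s then gives τ = 75.0 s, the consumption time. Sunday's first reading gives 73.9 s, about the same within the scatter, although Tuesday's flask holds 1.49 times the reagent of Sunday's.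

In the other extreme, consumption has caught up with the feed, and product trails the feed by τ, which gives 50.0 % at the end of dosing in Tuesday's flask. But T is just 2.00 times τ, so with τ held fixed the stock of starting material is still building and Tuesday's product should end above that line. My own sum with τ held fixed, (t − τ(1 − exp(−t/τ)))/T, gives 0.937 %, 9.00 %, 25.1 % and 56.8 %. Sunday's final 49.2 % is lower than that last figure, so I take it as an upper mark.

The forecast says 1 %, 10.4 %, 25.5 % and 52 %, reasoning that “the rate is nearly zero order in reagent”. Its last value is lower than mine.

Tuesday's flask gives 1.15 %, 9.87 %, 25.3 % and 53.3 %, and the forecast holds.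

    starting material + free catalyst ⇌ catalyst intermediate A (K = 26.0 L mol⁻¹, k = 84.1 L mol⁻¹ s⁻¹)
    catalyst intermediate B → free catalyst + product (k = 7.86 s⁻¹)
    reagent + catalyst intermediate A → catalyst intermediate B (k = 448 L mol⁻¹ s⁻¹)
    2 catalyst intermediate A → spent catalyst (k = 269 L mol⁻¹ s⁻¹)

At 1.55 min in Tuesday's flask, the half-life of free catalyst against starting material (forward step alone) is 0.23 s, while catalyst intermediate A has a half-life of 0.019 s against reagent and catalyst intermediate B 0.0882 s against its release, which makes capture the slowest of the three, yet it is 2.65 times the release time, so capture and release are of like size. Reckoned from the capture constant and free catalyst, τ is 71.0 s at 1.25 min and 85.3 s at 2.50 min. For Sunday's flask, the fixed-τ sum with 73.9 s gives 25.3 % at 1.50 min, where the reading was 24.5 %.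

(The data were generated by integration for substances that don't exist; scatter was added.)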